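The rate constants are invented; no experiment stands behind them.

Ask how much intermediate stands at the end in each vessel, and whether the vessel matters at all.

| flask | substrate | reagent | free catalyst | second catalyst | time | remark |
|---|---|---|---|---|---|---|
| autumn | 0.071 M | 0.0497 M (fed, over 10.0 h) | 3.5 mM | 0.14 mM | 20 h | a stirred flask in which reagent is dosed at a steady rate over 10.0 h without added volume, worked up at 20 h |
| summer | 0.071 M | 0.0497 M | 3.5 mM | 0.14 mM | 20 h | plug flow through a tube for 20 h, no back-mixing |
| winter | 0.071 M | 0.0497 M | 3.5 mM | 0.14 mM |  | a single well-mixed tank run continuously and read at steady state, 20 h in it on average |
| dawn | 0.071 M | 0.0497 M | 3.5 mM | 0.14 mM | 20 h | a closed flask charged with all of it at once and left for 20 h |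

1. the set-up with the highest amount of intermediate at the outlet or at the end, in percent of the substrate put in ("none" if the first two lie within 2 percentage points) (autumn / summer / winter / dawn / none)
2. amount of intermediate at the outlet or at the end, in percent of the substrate put in, autumn
3. amount of intermediate at the outlet or at the end, in percent of the substrate put in, summer
4. amount of intermediate at the outlet or at the end, in percent of the substrate put in, winter
5. amount of intermediate at the outlet or at the end, in percent of the substrate put in, dawn

- the stated concentrations are those of everything mixed, before any reaction; amounts are the same in each set-up
- the feed brings no volume worth counting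
- run time (autumn): 20 h

    reagent + second catalyst → spent catalyst (k1 = 0.365 M⁻¹ min⁻¹)
    substrate + free catalyst ⇌ free catalyst + intermediate (K2 = 0.32, k2 = 28.8 M⁻¹ min⁻¹)
    reagent + second catalyst + intermediate → second catalyst + product (k3 = 742 M⁻² min⁻¹)

Climb the ladder of half-lives rung by rung, taking the way back of the substrate step as its rate constant divided by its equilibrium constant. Free catalyst is not consumed in that step, so substrate and intermediate relax towards each other with a half-life of 1.67 min, and the intermediate holds a share f = 24.2% of the pool of the two, a pre-equilibrium. On the next rung, second catalyst goes to spent catalyst with a half-life of 38.2 min at the charged reagent. That is much longer than the relaxation, so I take f as standing while second catalyst lives, though in dawn and summer intermediate has to start from zero with reagent already present. Count the half-lives: dawn and summer allow 31.4 of them. Autumn, where reagent builds up through the feed, allows 23.6, reckoned as if the fed reagent stayed unused.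

Now compare the two steps that use second catalyst. Both are first order in reagent and in second catalyst, so those factors cancel in their ratio, and the turnover number is the product constant times the intermediate over the spending constant, 35.0 with the whole charged substrate as pool at share f. Carry the budget b, the second-catalyst charge times f times the product constant over the spending constant, 0.0690: in a batch or plug-flow vessel, while f stands, the pool falls by the factor exp(−b) when the charge is spent, however reagent arrives. Intermediate is then f·exp(−b): 22.6% in autumn, 22.6% in summer, 22.6% in dawn. The winter tank at steady state has spent a fraction 95.6% of its second catalyst, reckoned at the charged reagent, and its balance divides f by one plus b times that fraction, which gives 22.7%. That gap of 0.12 percentage points between winter and the other vessels is smaller than the margin, so I commit to no winner.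

The forecast gave 22.6%, 22.7%, 22.7% and 22.7% for autumn, summer, winter and dawn, and best none, reasoning that second catalyst “makes only about 35 turnovers”.

The simulation gives 22.6%, 22.7%, 22.7% and 22.7%, and best none. Product reads 6.66% of the charged substrate in autumn and 6.37% in dawn, beside the 6.67% that the budget b allots.

Take summer again with 5.6 × 10⁻⁴ M of second catalyst. The budget becomes 0.276, which gives 18.4% intermediate, and the computed flask reads 18.7%.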